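**Plan** (germacrane numbering: C1=C10(C14), C4(C15)=C5, lactone C6–O–C12(=O)–C11(=C13)–C7, C7–OH, C8–O-senecioyl, C9–OH)
- Retrosynthetic cuts, in order: the O8 acyl group and the O7/O9 protecting groups; then C7–C8, between the fully substituted carbinol C7 and C8, which opens the ten-membered ring to a 4-alkoxy-3-(chloromethyl)butenolide (a tetronate) carrying an aldehyde at C8; then C11–C13 and the tetronate C–O bonds (back to a γ-hydroxy ynoate), C6–C7 (propiolate + enal) and C1=C10 (Wittig).
- Enabling feature: C7 is both the β-carbon of the α-methylene-γ-lactone and the oxygenated neighbour of C8. C13=C11–C7(O)–C8(OH) is therefore the product pattern of an SE2' allylation of an aldehyde by a 3-(metallomethyl)tetronate, and the lactone can be in place before the carbocycle.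
- Forward order: C1–C6 phosphonium salt + C8–C10 ketone → Wittig → enal → alkynylation → lactone ring (tetronate, then C13) → ten-membered ring last, by a chromium-mediated Barbier closure that also creates the exocyclic methylene and leaves O8 as the only free hydroxyl → acylation and removal of PMB (O7) and TES (O9).
- Stereochemistry: C9 from methyl (S)-glycerate; Z-C1=C10 from the Wittig reaction of an α-silyloxy ketone; E-C4=C5 from syn-carboalumination; C6 from Zn/ProPhenol alkynylation; C7 and C8 in the ring closure (controlled by C6 and a chair transition state).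

Key step: step 13

Remark: (R,R)-ProPhenol is assumed to be the ligand antipode that gives the 4S alcohol 15 (otherwise its enantiomer is used), and methyl (S)-glycerate is taken as purchasable.

**Step 1**
Reactants: 1 5-chloropent-1-yne
Product: 3 (2E)-6-chloro-3-methylhex-2-en-1-ol, via alkenylalane 2 (not isolated)
Conditions: Me3Al, Cp2ZrCl2 (cat.), CH2Cl2, 0 °C to rt; n-BuLi, THF, −78 °C; (CH2O)n, −78 °C to rt; aq. HCl
Reagents that add atoms: trimethylaluminium, C[Al](C)C (methyl in 3, aluminium only in 2); formaldehyde (from paraformaldehyde), C=O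
Why: Negishi Zr-catalysed carboalumination adds Me and Al syn across the terminal alkyne (Me to the internal carbon), which fixes the E geometry of the future C4=C5 bond, and the derived alanate is hydroxymethylated with retention.

**Step 2**
Reactants: 3 (2E)-6-chloro-3-methylhex-2-en-1-ol
Product: 5 [(4E)-6-hydroxy-4-methylhex-4-en-1-yl]triphenylphosphonium iodide, via primary iodide 4 (not isolated)
Conditions: NaI, PPh3, MeCN, reflux
Reagents that add atoms: sodium iodide, [Na+].[I-]; triphenylphosphine, c1ccc(cc1)P(c1ccccc1)c1ccccc1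
Why: Finkelstein exchange followed by SN2 quaternisation of triphenylphosphine at the primary carbon; the allylic alcohol and the alkene are inert.

**Step 3**
Reactants: 6 methyl (2S)-2,3-dihydroxypropanoate
Product: 7 methyl (2S)-2,3-bis(triethylsilyloxy)propanoate
Conditions: TESCl, imidazole, DMF, 0 °C to rt
Reagents that add atoms: chlorotriethylsilane, CC[Si](Cl)(CC)CC
Why: Standard silylation of both hydroxyls; the stereocentre (the future C9) is not touched.

**Step 4**
Reactants: 7 methyl (2S)-2,3-bis(triethylsilyloxy)propanoate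
Product: 9 (3S)-3,4-bis(triethylsilyloxy)butan-2-one, via Weinreb amide 8 (not isolated)
Conditions: MeNHOMe·HCl, iPrMgCl, THF, −20 °C; then MeMgBr, −20 to 0 °C; aq. NH4Cl
Reagents that add atoms: methylmagnesium bromide, C[Mg]Br; N,O-dimethylhydroxylamine hydrochloride, CNOC.Cl (atoms only in 8)
Why: One-flask Weinreb ketone synthesis: the magnesium amide converts the ester into the Weinreb amide, whose chelated tetrahedral adduct with MeMgBr stops at the methyl ketone, and the α-silyloxy centre should not enolise at −20 °C.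

**Step 5**
Reactants: 5 hydroxy phosphonium iodide; 9 (3S)-3,4-bis(triethylsilyloxy)butan-2-one
Product: 11 (2E,6Z,8R)-3,7-dimethyl-8,9-bis(triethylsilyloxy)nona-2,6-dien-1-ol, via oxido ylide 10 (not isolated)
Conditions: NaHMDS (2.05 equiv), THF, −78 °C; then 9, −78 °C to rt
Reagents that add atoms: sodium bis(trimethylsilyl)amide, [Na+].C[Si](C)(C)[N-][Si](C)(C)C (sodium only in 10)
Why: Wittig olefination of an α-silyloxy methyl ketone with a non-stabilised ylide: kinetically controlled oxaphosphetane formation should place the oxygenated carbon cis to the ylide chain and give the Z C1=C10 bond; the second equivalent of base only holds the hydroxyl as its alkoxide.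

**Step 6**
Reactants: 11 dienol
Product: 12 (2E,6Z,8R)-3,7-dimethyl-8,9-bis(triethylsilyloxy)nona-2,6-dienal
Conditions: MnO2, CH2Cl2, rt
Reagents that add atoms: none
Why: MnO2 oxidises only the allylic primary alcohol to the E-enal; the silyl ethers and the Z-alkene are stable.

**Step 7**
Reactants: 12 enal; 13 methyl prop-2-ynoate
Product: 15 methyl (4S,5E,9Z,11R)-4-hydroxy-6,10-dimethyl-11,12-bis(triethylsilyloxy)dodeca-5,9-dien-2-ynoate, via zinc alkynylide 14 (not isolated)
Conditions: Me2Zn, (R,R)-ProPhenol (20 mol%), Ph3P=O (40 mol%), toluene, 4 °C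
Reagents that add atoms: dimethylzinc, C[Zn]C (zinc and methyl only in 14)
Why: Zn/ProPhenol-catalysed asymmetric alkynylation of the enal with the zinc acetylide of methyl propiolate; the dinuclear zinc catalyst selects the aldehyde face and sets the carbinol (future C6) as S.

**Step 8**
Reactants: 15 γ-hydroxy ynoate
Product: 17 (5S)-4-allyloxy tetronate, via oxa-Michael adduct 16 (not isolated)
Conditions: allyl alcohol (5 equiv), KOtBu (0.2 equiv), THF, 0 °C to rt
Reagents that add atoms: allyl alcohol, C=CCO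
Why: Alkoxide-catalysed oxa-Michael addition to the ynoate and lactonisation of the E-adduct onto the γ-hydroxyl (the 4-hydroxy-2-ynoate to 4-alkoxybutenolide synthesis); the C6–O bond is not broken, so its configuration is kept.

**Step 9**
Reactants: 17 allyl tetronate
Product: 19 (5S)-4-hydroxy-3-iodo tetronic acid, via tetronic acid 18 (not isolated)
Conditions: Pd(PPh3)4 (2 mol%), morpholine (1.5 equiv), THF, 0 °C; then I2 (1.05 equiv), aq. NaHCO3, 0 °C; cold pH 4 buffer work-up, used at once
Reagents that add atoms: iodine, II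
Why: Tsuji–Trost deallylation (allyl transfer to morpholine) unmasks the tetronate anion, a 1,3-dicarbonyl enolate that is iodinated at C3 far faster than the two trisubstituted alkenes react.

**Step 10**
Reactants: 19 3-iodotetronic acid
Product: 20 (5S)-3-iodo-4-[(4-methoxyphenyl)methoxy] tetronate
Conditions: 4-methoxybenzyl alcohol, PPh3, DIAD, THF, 0 °C to rt
Reagents that add atoms: 4-methoxybenzyl alcohol, COc1ccc(CO)cc1
Why: Mitsunobu etherification of the acidic 4-OH of the tetronic acid, the regioselective route to 4-O-alkyl tetronates; no stereocentre is involved.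

**Step 11**
Reactants: 20 3-iodo PMB tetronate
Product: 24 (5S)-3-(chloromethyl)-4-[(4-methoxyphenyl)methoxy] tetronate, via alkenylmagnesium chloride 21 (not isolated), via hydroxymethyl tetronate 22 (not isolated), via mesylate 23 (not isolated)
Conditions: iPrMgCl·LiCl, THF, −40 °C; formaldehyde (from dry paraformaldehyde), −40 to 0 °C; MsCl, LiCl, 0 °C to rt
Reagents that add atoms: formaldehyde, C=O; lithium chloride, [Li+].[Cl-]; isopropylmagnesium chloride, CC(C)[Mg]Cl (MgCl only in 21); methanesulfonyl chloride, CS(=O)(=O)Cl (mesyl only in 23)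
Why: Iodine–magnesium exchange of the activated alkenyl iodide, addition to formaldehyde, then mesylation and chloride displacement of the alkoxide in the same flask; the low temperature should keep the lactone and the acidic C6–H intact.

**Step 12**
Reactants: 24 chloromethyl tetronate
Product: 25 (2R,3Z,7E)-8-[(2S)-4-(chloromethyl)-3-[(4-methoxyphenyl)methoxy]-5-oxo-2,5-dihydrofuran-2-yl]-3,7-dimethyl-2-(triethylsilyloxy)octa-3,7-dienal
Conditions: (COCl)2, DMSO, CH2Cl2, −78 to −40 °C; Et3N, −78 to 0 °C
Reagents that add atoms: none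
Why: Direct Swern oxidation of a primary triethylsilyl ether: activated DMSO cleaves and oxidises the primary TES ether to the aldehyde, while the secondary TES ether, the allylic chloride and the α-stereocentre should stay in place at low temperature.

**Step 13**
Reactants: 25 chloro aldehyde
Product: 27 ring-closed C8 alcohol (7-O-PMB, 9-O-TES, α-methylene lactone), via allylchromium dichloride 26 (not isolated)
Conditions: CrCl2 (10 equiv), LiI (cat.), THF/DMF 4:1, rt, slow addition of 25 to about 2 mM; pH 7 buffer work-up at 0 °C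
Reagents that add atoms: chromium(II) chloride, Cl[Cr]Cl (chromium and chlorine only in 26)
Why: Proposed new method: two Cr(II) equivalents reduce the allylic C13–Cl bond to a primary σ-allylchromium(III) (26) that adds to the tethered aldehyde through its γ-carbon C7, the OPMB-bearing ring carbon of the tetronate, in a six-membered Zimmerman–Traxler transition state (SE2'), so that C7–C8 is formed, the double bond moves to C11=C13 and the α-methylene lactone appears; the closest known reactions are Nozaki–Hiyama/Barbier macrocyclisations of 2-(halomethyl)acrylates onto aldehydes and γ-additions of γ-alkoxyallylchromium reagents, but a 4-alkoxy-3-(halomethyl)butenolide has not been used as the allyl donor to build a fully substituted, oxygen-bearing carbon. The ten-membered carbocycle closes in the 10-exo mode at both termini (the aldehyde oxygen and C11=C13 stay outside the new ring). C7 (7S) should be set by C6: with C6–H eclipsing the C4=C5 bond (A1,3 strain against C15) the C3–C2 arm lies on the C5 face of the butenolide, so C8 is delivered syn to C5 and the lactone becomes cis-fused. C8 (8S) should follow from the chair in which C9 is equatorial (anti to C11) and O7, cis to the CH2Cr group, is axial, which ties the 7,8-relationship to the C7 face; the 9R silyloxy centre is a spectator whose C–O bond can stand anti to the forming bond. The step needs γ- over α-attack (secured by the closed transition state with chromium on the primary carbon; α-attack would give a 12-membered ring and keep the tetrasubstituted enol ether), aldehyde over lactone chemoselectivity (inherent to allylchromium reagents) and ring closure over oligomerisation (slow addition at high dilution).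

**Step 14**
Reactants: 27 ring-closed alcohol
Product: 28 C8 senecioate (7-O-PMB, 9-O-TES)
Conditions: 3-methylbut-2-enoyl chloride, pyridine, DMAP (cat.), CH2Cl2, 0 °C to rt
Reagents that add atoms: 3-methylbut-2-enoyl chloride, CC(C)=CC(=O)Cl
Why: DMAP-catalysed acylation of the only free hydroxyl (O8); pyridine instead of a trialkylamine avoids deconjugation of the acyl group through the vinylketene.

**Step 15**
Reactants: 28 senecioate
Product: 29 7-hydroxy-9-O-TES senecioate
Conditions: DDQ, CH2Cl2/pH 7 buffer, 0 °C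
Reagents that add atoms: none
Why: Oxidative cleavage of the PMB ether by DDQ (hydride abstraction, hydrolysis of the oxocarbenium ion); with C9 still silylated no neighbouring hydroxyl can trap the cation as an acetal.

**Step 16**
Reactants: 29 9-O-TES senecioate
Product: 30 target, (3aR,4S,5R,6Z,10E,11aS)-3a,5-dihydroxy-6,10-dimethyl-3-methylidene-2-oxo-2,3,3a,4,5,8,9,11a-octahydrocyclodeca[b]furan-4-yl 3-methylbut-2-enoate
Conditions: HF·pyridine, pyridine/THF, 0 °C
Reagents that add atoms: none
Why: Fluoride-mediated desilylation under buffered, weakly acidic conditions, which should leave the α-methylene lactone and both esters untouched and not promote acyl migration.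

**Compound list**
1 | 5-chloropent-1-yne | C#CCCCCl | starting material
2 | [(1E)-5-chloro-2-methylpent-1-en-1-yl]dimethylalumane (not isolated) | C[Al](C)/C=C(\C)CCCCl | intermediate
3 | (2E)-6-chloro-3-methylhex-2-en-1-ol | OC/C=C(\C)CCCCl | intermediate
4 | (2E)-6-iodo-3-methylhex-2-en-1-ol (not isolated) | OC/C=C(\C)CCCI | intermediate
5 | [(4E)-6-hydroxy-4-methylhex-4-en-1-yl]triphenylphosphonium iodide | OC/C=C(\C)CCC[P+](c1ccccc1)(c1ccccc1)c1ccccc1.[I-] | intermediate
6 | methyl (2S)-2,3-dihydroxypropanoate | COC(=O)[C@@H](O)CO | starting material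
7 | methyl (2S)-2,3-bis(triethylsilyloxy)propanoate | COC(=O)[C@@H](O[Si](CC)(CC)CC)CO[Si](CC)(CC)CC | intermediate
8 | (2S)-N-methoxy-N-methyl-2,3-bis(triethylsilyloxy)propanamide (not isolated) | CON(C)C(=O)[C@@H](O[Si](CC)(CC)CC)CO[Si](CC)(CC)CC | intermediate
9 | (3S)-3,4-bis(triethylsilyloxy)butan-2-one | CC(=O)[C@@H](O[Si](CC)(CC)CC)CO[Si](CC)(CC)CC | intermediate
10 | sodium (2E)-3-methyl-6-(triphenyl-λ5-phosphanylidene)hex-2-en-1-olate (not isolated) | [Na+].[O-]C/C=C(\C)CCC=P(c1ccccc1)(c1ccccc1)c1ccccc1 | intermediate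
11 | (2E,6Z,8R)-3,7-dimethyl-8,9-bis(triethylsilyloxy)nona-2,6-dien-1-ol | OC/C=C(\C)CC/C=C(/C)[C@@H](O[Si](CC)(CC)CC)CO[Si](CC)(CC)CC | intermediate
12 | (2E,6Z,8R)-3,7-dimethyl-8,9-bis(triethylsilyloxy)nona-2,6-dienal | O=C/C=C(\C)CC/C=C(/C)[C@@H](O[Si](CC)(CC)CC)CO[Si](CC)(CC)CC | intermediate
13 | methyl prop-2-ynoate | C#CC(=O)OC | starting material
14 | methyl 3-(methylzincio)prop-2-ynoate (not isolated) | C[Zn]C#CC(=O)OC | intermediate
15 | methyl (4S,5E,9Z,11R)-4-hydroxy-6,10-dimethyl-11,12-bis(triethylsilyloxy)dodeca-5,9-dien-2-ynoate | COC(=O)C#C[C@@H](O)/C=C(\C)CC/C=C(/C)[C@@H](O[Si](CC)(CC)CC)CO[Si](CC)(CC)CC | intermediate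
16 | methyl (2E,4S,5E,9Z,11R)-4-hydroxy-6,10-dimethyl-3-(prop-2-en-1-yloxy)-11,12-bis(triethylsilyloxy)dodeca-2,5,9-trienoate (not isolated) | COC(=O)/C=C(/OCC=C)[C@@H](O)/C=C(\C)CC/C=C(/C)[C@@H](O[Si](CC)(CC)CC)CO[Si](CC)(CC)CC | intermediate
17 | (5S)-5-[(1E,5Z,7R)-2,6-dimethyl-7,8-bis(triethylsilyloxy)octa-1,5-dien-1-yl]-4-(prop-2-en-1-yloxy)furan-2(5H)-one | O=C1C=C(OCC=C)[C@H](/C=C(\C)CC/C=C(/C)[C@@H](O[Si](CC)(CC)CC)CO[Si](CC)(CC)CC)O1 | intermediate
18 | (5S)-5-[(1E,5Z,7R)-2,6-dimethyl-7,8-bis(triethylsilyloxy)octa-1,5-dien-1-yl]-4-hydroxyfuran-2(5H)-one (present as morpholinium salt, not isolated) | O=C1C=C(O)[C@H](/C=C(\C)CC/C=C(/C)[C@@H](O[Si](CC)(CC)CC)CO[Si](CC)(CC)CC)O1 | intermediate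
19 | (5S)-5-[(1E,5Z,7R)-2,6-dimethyl-7,8-bis(triethylsilyloxy)octa-1,5-dien-1-yl]-4-hydroxy-3-iodofuran-2(5H)-one | O=C1C(I)=C(O)[C@H](/C=C(\C)CC/C=C(/C)[C@@H](O[Si](CC)(CC)CC)CO[Si](CC)(CC)CC)O1 | intermediate
20 | (5S)-5-[(1E,5Z,7R)-2,6-dimethyl-7,8-bis(triethylsilyloxy)octa-1,5-dien-1-yl]-3-iodo-4-[(4-methoxyphenyl)methoxy]furan-2(5H)-one | O=C1C(I)=C(OCc2ccc(OC)cc2)[C@H](/C=C(\C)CC/C=C(/C)[C@@H](O[Si](CC)(CC)CC)CO[Si](CC)(CC)CC)O1 | intermediate
21 | 3-(chloromagnesio) analogue of 20, magnesium in place of iodine (not isolated) | O=C1C([Mg]Cl)=C(OCc2ccc(OC)cc2)[C@H](/C=C(\C)CC/C=C(/C)[C@@H](O[Si](CC)(CC)CC)CO[Si](CC)(CC)CC)O1 | intermediate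
22 | (5S)-5-[(1E,5Z,7R)-2,6-dimethyl-7,8-bis(triethylsilyloxy)octa-1,5-dien-1-yl]-3-(hydroxymethyl)-4-[(4-methoxyphenyl)methoxy]furan-2(5H)-one (as magnesium alkoxide, not isolated) | O=C1C(CO)=C(OCc2ccc(OC)cc2)[C@H](/C=C(\C)CC/C=C(/C)[C@@H](O[Si](CC)(CC)CC)CO[Si](CC)(CC)CC)O1 | intermediate
23 | methanesulfonate of 22 (not isolated) | O=C1C(COS(C)(=O)=O)=C(OCc2ccc(OC)cc2)[C@H](/C=C(\C)CC/C=C(/C)[C@@H](O[Si](CC)(CC)CC)CO[Si](CC)(CC)CC)O1 | intermediate
24 | (5S)-3-(chloromethyl)-5-[(1E,5Z,7R)-2,6-dimethyl-7,8-bis(triethylsilyloxy)octa-1,5-dien-1-yl]-4-[(4-methoxyphenyl)methoxy]furan-2(5H)-one | O=C1C(CCl)=C(OCc2ccc(OC)cc2)[C@H](/C=C(\C)CC/C=C(/C)[C@@H](O[Si](CC)(CC)CC)CO[Si](CC)(CC)CC)O1 | intermediate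
25 | (2R,3Z,7E)-8-[(2S)-4-(chloromethyl)-3-[(4-methoxyphenyl)methoxy]-5-oxo-2,5-dihydrofuran-2-yl]-3,7-dimethyl-2-(triethylsilyloxy)octa-3,7-dienal | O=C1C(CCl)=C(OCc2ccc(OC)cc2)[C@H](/C=C(\C)CC/C=C(/C)[C@@H](O[Si](CC)(CC)CC)C=O)O1 | intermediate
26 | allylchromium(III) dichloride from 25, CrCl2 in place of the allylic chlorine (not isolated) | O=C1C(C[Cr](Cl)Cl)=C(OCc2ccc(OC)cc2)[C@H](/C=C(\C)CC/C=C(/C)[C@@H](O[Si](CC)(CC)CC)C=O)O1 | intermediate
27 | (3aS,4S,5R,6Z,10E,11aS)-4-hydroxy-3a-[(4-methoxyphenyl)methoxy]-6,10-dimethyl-3-methylidene-5-(triethylsilyloxy)-3a,4,5,8,9,11a-hexahydrocyclodeca[b]furan-2(3H)-one (same spatial arrangement as 30; the 3a descriptor changes letter only because O8 is not acylated) | C=C1C(=O)O[C@H]2/C=C(\C)CC/C=C(/C)[C@@H](O[Si](CC)(CC)CC)[C@H](O)[C@@]12OCc1ccc(OC)cc1 | intermediate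
28 | (3aR,4S,5R,6Z,10E,11aS)-3a-[(4-methoxyphenyl)methoxy]-6,10-dimethyl-3-methylidene-2-oxo-5-(triethylsilyloxy)-2,3,3a,4,5,8,9,11a-octahydrocyclodeca[b]furan-4-yl 3-methylbut-2-enoate | C=C1C(=O)O[C@H]2/C=C(\C)CC/C=C(/C)[C@@H](O[Si](CC)(CC)CC)[C@H](OC(=O)C=C(C)C)[C@@]12OCc1ccc(OC)cc1 | intermediate
29 | (3aR,4S,5R,6Z,10E,11aS)-3a-hydroxy-6,10-dimethyl-3-methylidene-2-oxo-5-(triethylsilyloxy)-2,3,3a,4,5,8,9,11a-octahydrocyclodeca[b]furan-4-yl 3-methylbut-2-enoate | C=C1C(=O)O[C@H]2/C=C(\C)CC/C=C(/C)[C@@H](O[Si](CC)(CC)CC)[C@H](OC(=O)C=C(C)C)[C@@]12O | intermediate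
30 | (3aR,4S,5R,6Z,10E,11aS)-3a,5-dihydroxy-6,10-dimethyl-3-methylidene-2-oxo-2,3,3a,4,5,8,9,11a-octahydrocyclodeca[b]furan-4-yl 3-methylbut-2-enoate | C=C1C(=O)O[C@H]2/C=C(\C)CC/C=C(/C)[C@@H](O)[C@H](OC(=O)C=C(C)C)[C@@]12O | target

**Totals**
Total step count: 16. Longest linear sequence: 14 steps (steps 1, 2, 5–16 from 1; the branch from 6, steps 3, 4, 5–16, is equally long).

**Steps most likely to fail**

1. Step 13 (Proposed new method). The allylchromium may not react through its hindered, alkoxy-bearing γ-carbon (protonation, coupling at the primary carbon, oligomerisation). The aldehyde may also be delivered to the C7 face anti to C5, or the chromium alkoxide may shift the lactone from O6 to O8. The fallback is an intramolecular allylboration and sets out from 24. Pd-catalysed borylation of the allylic chloride with bis(pinacolato)diboron (Pd2(dba)3, THF, 50 °C) should give the primary allyl pinacolboronate F1. The direct Swern oxidation of step 12 should then give the boronate aldehyde F2. Warmed in dilute toluene (about 2 mM, 60 °C, Sc(OTf)3 catalyst if slow), F2 should close through the boron-bound six-membered transition state, which enforces γ-attack and needs neither a reductant nor a Lewis-acidic metal alkoxide, to the cyclic borate ester F3. Hydrolysis on work-up (aqueous NaHCO3, triethanolamine) returns to the route at 27.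

2. Step 11. Proton transfer from the acidic ring C–H at C6 to the alkenylmagnesium would destroy the reagent and the C6 configuration. The Grignard reagents may also add to the lactone, or the one-flask mesylation and chloride exchange may stay incomplete. The fallback is a Stille hydroxymethylation, which involves no carbanion, and sets out from 20. Coupling with (tributylstannyl)methanol (Pd2(dba)3, AsPh3, dioxane, 60 °C) should give the alcohol 22, now isolated. Separate treatment with MsCl, 2,4,6-collidine and LiCl in DMF at 0 °C (through 23) returns to the route at 24. No compound outside the list is made.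

3. Step 9. Pd(0) may ionise the allylic lactone C6–O bond, or the strongly acidic iodotetronic acid 19 may strip the triethylsilyl ethers during isolation. The fallback avoids the free tetronic acid and iodinates the enol ether instead; it sets out from 15. 4-Methoxybenzyl alcohol with catalytic KOtBu (as in step 8) should give, through the PMB oxa-Michael adduct F4, the PMB tetronate F5. Iodination of F5 at C3 with N-iodosuccinimide (MeCN, catalytic TFA, −20 to 0 °C, dark) returns to the route at 20 and bypasses 17–19. The price is a less secure chemoselectivity against the two trisubstituted alkenes and the anisyl ring.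

**Further compounds**
F1 | step 13 | (5S)-5-[(1E,5Z,7R)-2,6-dimethyl-7,8-bis(triethylsilyloxy)octa-1,5-dien-1-yl]-4-[(4-methoxyphenyl)methoxy]-3-[(4,4,5,5-tetramethyl-1,3,2-dioxaborolan-2-yl)methyl]furan-2(5H)-one | O=C1C(CB2OC(C)(C)C(C)(C)O2)=C(OCc2ccc(OC)cc2)[C@H](/C=C(\C)CC/C=C(/C)[C@@H](O[Si](CC)(CC)CC)CO[Si](CC)(CC)CC)O1
F2 | step 13 | (2R,3Z,7E)-8-[(2S)-3-[(4-methoxyphenyl)methoxy]-5-oxo-4-[(4,4,5,5-tetramethyl-1,3,2-dioxaborolan-2-yl)methyl]-2,5-dihydrofuran-2-yl]-3,7-dimethyl-2-(triethylsilyloxy)octa-3,7-dienal | O=C1C(CB2OC(C)(C)C(C)(C)O2)=C(OCc2ccc(OC)cc2)[C@H](/C=C(\C)CC/C=C(/C)[C@@H](O[Si](CC)(CC)CC)C=O)O1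
F3 | step 13 | O8-(4,4,5,5-tetramethyl-1,3,2-dioxaborolan-2-yl) borate ester of 27 | C=C1C(=O)O[C@H]2/C=C(\C)CC/C=C(/C)[C@@H](O[Si](CC)(CC)CC)[C@H](OB3OC(C)(C)C(C)(C)O3)[C@@]12OCc1ccc(OC)cc1
F0 | step 11 | none | none
F4 | step 9 | methyl (2E,4S,5E,9Z,11R)-4-hydroxy-3-[(4-methoxyphenyl)methoxy]-6,10-dimethyl-11,12-bis(triethylsilyloxy)dodeca-2,5,9-trienoate | COC(=O)/C=C(/OCc1ccc(OC)cc1)[C@@H](O)/C=C(\C)CC/C=C(/C)[C@@H](O[Si](CC)(CC)CC)CO[Si](CC)(CC)CC
F5 | step 9 | (5S)-5-[(1E,5Z,7R)-2,6-dimethyl-7,8-bis(triethylsilyloxy)octa-1,5-dien-1-yl]-4-[(4-methoxyphenyl)methoxy]furan-2(5H)-one | O=C1C=C(OCc2ccc(OC)cc2)[C@H](/C=C(\C)CC/C=C(/C)[C@@H](O[Si](CC)(CC)CC)CO[Si](CC)(CC)CC)O1
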